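## Structural features

The target is a labdane of the normal (5S,9S,10S) series: a trans-fused decalin (ring A = C1–C5, C10; ring B = C5–C10) with a gem-dimethyl group on C4, an angular methyl group on C10 and an exocyclic methylene (C17) on C8. C9 carries a side chain in which C11 is a secondary acetate, C12 a methylene group and C13–C16 an α-substituted butenolide whose carbonyl carbon C16 is bonded to C13. The four stereocentres C5, C10, C9 and C11 are contiguous: C5/C10 define the trans ring fusion, C9 sits between the quaternary C10, the sp2 carbon C8 and the carbinol carbon C11, and C11 is R. Fragile groups are the C8(17) methylene (acid-induced migration into the ring, ene reactions, hydroboration), the butenolide (base-induced double-bond shift, hydride and conjugate attack), the acetate, and C9–H whenever C8 is a carbonyl group. The real difficulty is the C9/C11 pair: a bond made at C9 of a finished decalin has to form on a hindered face next to C10, and an 8-ketone would have to be olefinated beside an epimerisable centre. The key step uses the fact that C8 is an alkene carbon bonded only to C17, C7 and C9. With C8 as the enol triflate C8(OTf)=C17 and C7 as the terminus of a vinyl group on C5, ring B can be closed by a C7–C8 sp3–sp2 coupling that delivers the methylene directly and leaves C9 and C11, set earlier in an open chain, untouched.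

## Logic of the disconnections

**30 ⇒ 28 (through 29).** No skeletal bond is cut; the lactone is unravelled by functional-group change. The C16 carbonyl and the C15–O single bond of 30 go back to the C16–Si and C15–H positions of the furan in 28. The furan tolerates hydride, organomagnesium, amide base, borane and palladium chemistry that the butenolide would not. Silicon on C16 decides which furan α-carbon becomes the carbonyl, so the lactone comes out α-substituted (C13 bonded to C16). The gain is that the most sensitive group is absent from every earlier intermediate. The forward step must oxidise the furan faster than the C8(17) alkene and reduce the lactol carbon C15 without touching the acetate.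

**28 ⇒ 27 ⇒ 26.** The C11–O acyl bond of 28 is cut to 27, and the C11–O–Si bond is restored in 26. An ester on C11 would not survive methyl addition, enolate triflation and aqueous carbonate, so the acetate enters after ring B is closed. In 26 and in all compounds before it the C11 oxygen carries a triethylsilyl group, not a tert-butyldimethylsilyl group. The bulkier ether on this hindered carbinol would need forcing fluoride, which also attacks the furyl C16–Si bond, and loss of that silicon would remove the regiocontrol of the last step. The forward steps must cleave O–Si beside an aryl C–Si bond and acylate a hindered secondary alcohol.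

**26 ⇒ 24 (through 25).** The C7–C8 bond of ring B is cut. C8 becomes the carbon of an enol triflate (C8=C17 retained) and C7 the terminal carbon of a vinyl group on C5, which is converted to a C7 borane in the flask. This removes ring B and leaves a monocyclic ring A with two arms. It avoids olefination of an 8-ketone and avoids any bond formation at C9 on a decalin. The configurations written for 24 and 26 at C5, C10, C9 and C11 were checked against 30 and agree atom for atom, so no stereocentre changes in this step. The forward step needs hydroboration of the vinyl group only, and ring closure faster than β-hydride elimination or triflate hydrolysis.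

**24 ⇒ 22 ⇒ 21 ⇒ 20 ⇒ 19.** The O–S bond of the triflate is cut to the methyl ketone 22. The C8–C17 bond is cut (through carbinol 21) to the aldehyde 20, and the C8–H bond of 20 to the N-acyl auxiliary of 19. C8 is flanked by C9, which carries the quaternary C10; the smallest nucleophile, hydride, is therefore used to release the auxiliary, and C17 is added to the unhindered aldehyde. The forward steps must enolise 22 towards C17 only and must not epimerise C9.

**19 ⇒ 18 ⇒ 11 + 16 (through 17).** The O–Si bond and then the C9–C11 bond are cut. The C9/C11 relationship of 24 is a syn-aldol relationship; with the carbonyl carbon C8 as C1 of the acyl chain it is (2S,3R). This is the syn adduct that the (S)-configured auxiliary 10 gives through the non-chelated transition state. Both stereocentres are thus set in an open chain under auxiliary control. The forward step needs a Z-enolate at a neopentyl-type carbon, and addition to an enolisable aldehyde faster than proton transfer.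

**16 ⇒ 15 ⇒ 13 ⇒ 12 (through 14).** The aldehyde goes back to the alcohol 15, the C12–C13 bond (furan C3 to the two-carbon unit) is cut to the bromide 13, and the C16–Si bond to 12. The forward steps need metalation of 12 at the carbon between oxygen and bromine, and bromine–lithium exchange without migration of lithium.

**11 ⇒ 9 + 10; 9 ⇒ 8 ⇒ 6 ⇒ 5 (through 7).** The C8–N bond is cut to acid 9 and auxiliary 10, and the acid goes back to the tert-butyl ester 8. The C1 methylene of 8 is traced back to the tosylhydrazone 6 and the ketone 5. Free hydrazine and strong base are excluded because 5 is a γ-keto ester and would close to a dihydropyridazinone. A dissolving or hydrogenating desulfurisation is excluded by the vinyl group. A hydride reduction of the tosylhydrazone meets both limits.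

**5 ⇒ 1 + 2 + 3 (through 4).** The C5–C6 bond (vinyl to the β-carbon of the enone) and the C9–C10 bond (acetate arm to the enolate carbon) are cut. Both ring-A stereocentres and all carbons of ring A, C6, C7, C9 and C8 then come from three commercial compounds in one operation. The forward step needs face-selective vinyl transfer to a β-carbon next to the quaternary C4, and C-alkylation of a tetrasubstituted enolate anti to the new vinyl group.

## Other disconnections considered

**Alternative 1:** The cut is the same pair of bonds as in step 1 here (C5–C6 and C9–C10), but with a four-carbon arm. The Grignard reagent [4-(trimethylsilyl)but-3-yn-1-yl]magnesium bromide A1 would add to 1 under copper/ferrocenyl diphosphine catalysis, and the enolate would be alkylated with 3 to give the trans keto ester A2.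
- In its favour: an sp3 Grignard reagent is the nucleophile class for which this catalysis is best established, so the enantio-determining step stands on firmer ground than vinyl transfer; on this point the alternative is the better plan. C6, C7, C8 and C17 arrive together, so neither a hydroboration nor an enol triflate is needed.
- Equal: the trans-selective alkylation at C10 and the removal of the C1 carbonyl beside a γ-ester are the same problems in both plans.
- Against it here: ring B would have to be closed by a C8–C9 bond, for instance by cyclisation of a C9 enolate, enol ether or α-carbonyl radical onto the alkyne. That type of 6-exo-dig closure from a singly activated carbon is less general than a B-alkyl Suzuki coupling. C9 would become stereogenic in the ring closure, and C11 (the ester carbon of A2) would have to be set afterwards on the decalin under substrate control. The chosen plan sets both under auxiliary control before ring closure.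
- Step economy: probably equal or slightly better for the alternative up to the decalin, but with less secure stereocontrol afterwards.

**Alternative 2:** The cut is C4–C5 and C9–C10 of the decalin. A protonation-initiated terpene cyclase would convert (2E,6E)-farnesyl diphosphate A3 into (5S,9S,10S)-albicanol A4.
- In its favour: one step would form both rings, C5, C9, C10 and the C8 methylene with the selectivity of an enzyme-templated chair–chair cation cyclisation. In step count and in control of the ring stereocentres this is clearly the better plan.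
- Against it here: it depends on access to the enzyme and to A3 in quantity. C11 would then be set by adding a C12–C16 nucleophile to albicanal A5, obtained by oxidation of A4. A5 is a β,γ-unsaturated aldehyde with an epimerisable C9 and a tendency to move its double bond into conjugation, and the configuration at C11 would rest on substrate (Felkin–Anh) control alone.
- Comparison: the chosen plan is much longer, but it is purely chemical, starts from bulk chemicals, and sets C9/C11 with a reagent-controlled reaction. The two are equal in that both deliver the methylene without olefination of a ketone.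

**Alternative 3:** The cut is C13–C16 and C16–O of the lactone. The (Z)-iodoallyl alcohol A6 would be carbonylated under palladium catalysis and base to the silyl-protected butenolide A7.
- In its favour: the position of iodine fixes the lactone regiochemistry without any directing group. No photo-oxidation is run beside the C8(17) alkene, so in chemoselectivity towards that alkene it is the equal or the better of the last step here. The cis geometry needed for lactonisation follows from a directed trans-hydroalumination–iodination of a 2-alkyn-1-ol.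
- Against it here: an alkyne or alkenyl iodide in the side chain is not compatible with closing ring B by hydroboration and palladium coupling, since the borane adds to alkynes and the iodide competes with the triflate. The C12–C15 chain would therefore have to be attached after ring closure, or ring B closed in another way. The silyl ether of A7 must also be exchanged for the acetate in the presence of the butenolide.
- Comparison: it is an alternative end-game, not an alternative ring construction. From the decalin it would need more operations (hydrometalation–iodination, carbonylation, desilylation, acetylation) than the single oxidation–reduction of a furan that was carried through from the aldol step.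

Key step: step 15

Assumption: in step 1 the antipode of the ferrocenyl diphosphine is the one that delivers vinyl to the face of 1 giving the (S) configuration at the vinyl-bearing carbon; if the sense of induction is the opposite, the mirror-image ligand is used.

## Route

**Step 1**
Reactants: 1 2,4,4-trimethylcyclohex-2-en-1-one; 2 vinylmagnesium bromide; 3 tert-butyl bromoacetate
Product: 5 tert-butyl 2-[(1R,2S)-2-ethenyl-1,3,3-trimethyl-6-oxocyclohexyl]acetate, via bromomagnesium enolate 4 (not isolated)
Conditions: CuBr·SMe2 (5 mol %), (R)-1-[(SP)-2-(diphenylphosphino)ferrocenyl]ethyldicyclohexylphosphine (6 mol %), t-BuOMe, −78 → −40 °C; then 3, DMPU, −40 °C → rt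
Reagents that add atoms: none
Why: Copper-catalysed enantioselective conjugate addition of a Grignard reagent to an α-substituted cyclohexenone with in situ enolate alkylation; the chiral copper–diphosphine complex transfers vinyl to one face of the β-carbon (C5). The regiodefined enolate 4 is then alkylated at C10 by the activated bromide anti to the adjacent pseudo-axial vinyl group, which makes the quaternary centre with the acetate arm trans to vinyl; the tert-butyl ester suppresses attack at the ester carbonyl.

**Step 2**
Reactants: 5 tert-butyl 2-[(1R,2S)-2-ethenyl-1,3,3-trimethyl-6-oxocyclohexyl]acetate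
Product: 6 tert-butyl 2-[(1R,2S)-2-ethenyl-1,3,3-trimethyl-6-{2-[(4-methylphenyl)sulfonyl]hydrazinylidene}cyclohexyl]acetate
Conditions: TsNHNH2 (1.5 equiv), PPTS (cat.), EtOH, 70 °C
Reagents that add atoms: 4-methylbenzenesulfonohydrazide, Cc1ccc(cc1)S(=O)(=O)NN
Why: Acid-catalysed hydrazone formation at the only ketone; the sulfonamide nitrogen is too weak a nucleophile to attack the tert-butyl ester, and the quaternary α-carbon cannot epimerise.

**Step 3**
Reactants: 6 tert-butyl 2-[(1R,2S)-2-ethenyl-1,3,3-trimethyl-6-{2-[(4-methylphenyl)sulfonyl]hydrazinylidene}cyclohexyl]acetate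
Product: 8 tert-butyl 2-[(1R,2S)-2-ethenyl-1,3,3-trimethylcyclohexyl]acetate, via N-boryl tosylhydrazine 7 (not isolated)
Conditions: catecholborane (3 equiv), CHCl3, 0 °C → rt; then NaOAc·3H2O, 60 °C
Reagents that add atoms: none
Why: Caglioti-type reduction of a tosylhydrazone: hydride adds to C=N to give 7, and acetate then induces loss of sulfinate and dinitrogen, leaving the C1 methylene. Catecholborane does not hydroborate the isolated vinyl group at this temperature, and no free hydrazine is present to condense with the γ-ester.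

**Step 4**
Reactants: 8 tert-butyl 2-[(1R,2S)-2-ethenyl-1,3,3-trimethylcyclohexyl]acetate
Product: 9 2-[(1R,2S)-2-ethenyl-1,3,3-trimethylcyclohexyl]acetic acid
Conditions: CF3CO2H/CH2Cl2 (1:4), 0 °C → rt
Reagents that add atoms: none
Why: Acidolysis of the tert-butyl ester with loss of isobutene; the monosubstituted alkene is not protonated by this acid at room temperature.

**Step 5**
Reactants: 9 2-[(1R,2S)-2-ethenyl-1,3,3-trimethylcyclohexyl]acetic acid; 10 (4S)-4-benzyl-1,3-thiazolidine-2-thione
Product: 11 (4S)-4-benzyl-3-{2-[(1R,2S)-2-ethenyl-1,3,3-trimethylcyclohexyl]acetyl}-1,3-thiazolidine-2-thione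
Conditions: EDC·HCl, DMAP (cat.), CH2Cl2, 0 °C → rt
Reagents that add atoms: none
Why: Carbodiimide-mediated N-acylation of the thiazolidinethione with DMAP as acyl-transfer catalyst, a standard way to make N-acyl thiazolidinethiones from free acids.

**Step 6**
Reactants: 12 3-bromofuran
Product: 13 3-bromo-2-(trimethylsilyl)furan
Conditions: LiN(i-Pr)2, THF, −78 °C; Me3SiCl, −78 °C → rt
Reagents that add atoms: chlorotrimethylsilane, C[Si](C)(C)Cl
Why: Directed metalation: the amide base removes the proton at C2, which is flanked by the ring oxygen and bromine, and the lithiofuran is C-silylated; at −78 °C bromine does not migrate.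

**Step 7**
Reactants: 13 3-bromo-2-(trimethylsilyl)furan
Product: 15 2-[2-(trimethylsilyl)furan-3-yl]ethan-1-ol, via 3-furyllithium 14 (not isolated)
Conditions: n-BuLi, Et2O, −78 °C; then oxirane, BF3·OEt2, −78 °C; H2O
Reagents that add atoms: oxirane, C1CO1
Why: Bromine–lithium exchange gives 14, whose C2 position is blocked by silicon, and BF3-assisted opening of the epoxide by the aryllithium forms the C12–C13 bond.

**Step 8**
Reactants: 15 2-[2-(trimethylsilyl)furan-3-yl]ethan-1-ol
Product: 16 2-[2-(trimethylsilyl)furan-3-yl]acetaldehyde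
Conditions: Dess–Martin periodinane, NaHCO3, CH2Cl2, 0 °C → rt; used at once
Reagents that add atoms: none
Why: Dess–Martin oxidation under buffered, non-basic conditions gives the enolisable arylacetaldehyde without self-condensation or protodesilylation.

**Step 9**
Reactants: 11 (4S)-4-benzyl-3-{2-[(1R,2S)-2-ethenyl-1,3,3-trimethylcyclohexyl]acetyl}-1,3-thiazolidine-2-thione; 16 2-[2-(trimethylsilyl)furan-3-yl]acetaldehyde
Product: 18 (4S)-4-benzyl-3-{(2S,3R)-2-[(1S,2S)-2-ethenyl-1,3,3-trimethylcyclohexyl]-3-hydroxy-4-[2-(trimethylsilyl)furan-3-yl]butanoyl}-1,3-thiazolidine-2-thione, via chlorotitanium enolate 17 (not isolated)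
Conditions: TiCl4 (1.05 equiv), i-Pr2NEt (1.1 equiv), N-methyl-2-pyrrolidinone (1.1 equiv), CH2Cl2, 0 °C; then 16 (1.5 equiv), −78 → 0 °C
Reagents that add atoms: none
Why: Titanium-mediated, auxiliary-controlled syn-aldol of an N-acyl thiazolidinethione: soft enolisation gives the Z-enolate 17, and with the pyrrolidinone on titanium the thiocarbonyl does not chelate. The aldehyde then reacts through a chair-like Zimmerman–Traxler transition state on the enolate face away from the benzyl group, which sets C9 and C11 syn as (2S,3R), the configuration of the target.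

**Step 10**
Reactants: 18 (4S)-4-benzyl-3-{(2S,3R)-2-[(1S,2S)-2-ethenyl-1,3,3-trimethylcyclohexyl]-3-hydroxy-4-[2-(trimethylsilyl)furan-3-yl]butanoyl}-1,3-thiazolidine-2-thione
Product: 19 (4S)-4-benzyl-3-{(2S,3R)-2-[(1S,2S)-2-ethenyl-1,3,3-trimethylcyclohexyl]-3-[(triethylsilyl)oxy]-4-[2-(trimethylsilyl)furan-3-yl]butanoyl}-1,3-thiazolidine-2-thione
Conditions: Et3SiOTf, 2,6-lutidine, CH2Cl2, −78 → 0 °C
Reagents that add atoms: triethylsilyl trifluoromethanesulfonate, CC[Si](CC)(CC)OS(=O)(=O)C(F)(F)F
Why: O-silylation of the secondary alcohol with a silyl triflate and a hindered base; it blocks retro-aldol cleavage and dehydration in the following steps.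

**Step 11**
Reactants: 19 (4S)-4-benzyl-3-{(2S,3R)-2-[(1S,2S)-2-ethenyl-1,3,3-trimethylcyclohexyl]-3-[(triethylsilyl)oxy]-4-[2-(trimethylsilyl)furan-3-yl]butanoyl}-1,3-thiazolidine-2-thione
Product: 20 (2S,3R)-2-[(1S,2S)-2-ethenyl-1,3,3-trimethylcyclohexyl]-3-[(triethylsilyl)oxy]-4-[2-(trimethylsilyl)furan-3-yl]butanal
Conditions: i-Bu2AlH, CH2Cl2, −78 °C; aq. potassium sodium tartrate
Reagents that add atoms: none
Why: Partial reduction of an N-acyl thiazolidinethione to the aldehyde: the aluminium hemiaminal is stable at −78 °C and releases aldehyde and auxiliary on work-up. Hydride is small enough for the neopentyl-type C8 carbonyl.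

**Step 12**
Reactants: 20 (2S,3R)-2-[(1S,2S)-2-ethenyl-1,3,3-trimethylcyclohexyl]-3-[(triethylsilyl)oxy]-4-[2-(trimethylsilyl)furan-3-yl]butanal
Product: 21 (3R,4R)-3-[(1S,2S)-2-ethenyl-1,3,3-trimethylcyclohexyl]-4-[(triethylsilyl)oxy]-5-[2-(trimethylsilyl)furan-3-yl]pentan-2-ol (both epimers at C2)
Conditions: MeMgBr, Et2O, −78 → 0 °C
Reagents that add atoms: methylmagnesium bromide, C[Mg]Br
Why: Grignard addition to the aldehyde introduces C17; the configuration of the new carbinol carbon C8 is irrelevant because it is oxidised in the next step.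

**Step 13**
Reactants: 21 (3R,4R)-3-[(1S,2S)-2-ethenyl-1,3,3-trimethylcyclohexyl]-4-[(triethylsilyl)oxy]-5-[2-(trimethylsilyl)furan-3-yl]pentan-2-ol
Product: 22 (3S,4R)-3-[(1S,2S)-2-ethenyl-1,3,3-trimethylcyclohexyl]-4-[(triethylsilyl)oxy]-5-[2-(trimethylsilyl)furan-3-yl]pentan-2-one
Conditions: Dess–Martin periodinane, NaHCO3, CH2Cl2, 0 °C → rt
Reagents that add atoms: none
Why: Dess–Martin oxidation of the secondary alcohol; the buffered medium does not epimerise C9 or eliminate the β-silyloxy group.

**Step 14**
Reactants: 22 (3S,4R)-3-[(1S,2S)-2-ethenyl-1,3,3-trimethylcyclohexyl]-4-[(triethylsilyl)oxy]-5-[2-(trimethylsilyl)furan-3-yl]pentan-2-one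
Product: 24 (3S,4R)-3-[(1S,2S)-2-ethenyl-1,3,3-trimethylcyclohexyl]-4-[(triethylsilyl)oxy]-5-[2-(trimethylsilyl)furan-3-yl]pent-1-en-2-yl trifluoromethanesulfonate, via potassium enolate 23 (not isolated)
Conditions: KN(SiMe3)2, THF, −78 °C; then PhNTf2, −78 → 0 °C
Reagents that add atoms: N-phenylbis(trifluoromethanesulfonimide), FC(F)(F)S(=O)(=O)N(c1ccccc1)S(=O)(=O)C(F)(F)F
Why: Kinetic deprotonation of the methyl ketone at the unhindered C17 methyl group and O-sulfonylation of enolate 23 give the 1,1-disubstituted enol triflate. C9–H is shielded by C10 and C11 and is not removed, so neither epimerisation nor β-elimination occurs.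

**Step 15**
Reactants: 24 (3S,4R)-3-[(1S,2S)-2-ethenyl-1,3,3-trimethylcyclohexyl]-4-[(triethylsilyl)oxy]-5-[2-(trimethylsilyl)furan-3-yl]pent-1-en-2-yl trifluoromethanesulfonate
Product: 26 (11R)-11-(triethylsilyloxy)-16-(trimethylsilyl)-15,16-epoxylabda-8(17),13(16),14-triene, via B-alkyl-9-BBN 25 (not isolated)
Conditions: 9-BBN (1.5 equiv), THF, 0 → 40 °C; then H2O, PdCl2(dppf) (10 mol %), AsPh3 (10 mol %), Cs2CO3 (3 equiv), DMF/THF/H2O, 0.01 M, 50 °C
Reagents that add atoms: none
Why: Hydroboration followed by intramolecular B-alkyl Suzuki–Miyaura coupling, the known route from ω-boryl alkenyl halides or triflates to methylenecycloalkanes. 9-BBN adds anti-Markovnikov to the monosubstituted C6=C7 bond and places boron on C7 to give 25. Zerovalent palladium formed from PdCl2(dppf) inserts into the C8–O bond of the enol triflate; base converts the borane into a borate, the primary alkyl group passes from boron to divalent palladium, and reductive elimination from the seven-membered palladacycle forms C7–C8. Ring B closes as a six-membered ring with the C8=C17 bond outside it (6-exo with respect to the alkene); the trans-diequatorial C5 and C10 arms on chair ring A hold C7 and C8 close, so the trans-decalin forms without strain. No stereocentre is created, and C5, C10, C9 and C11 are untouched because none of their bonds is involved and no enolisable carbonyl is present. The selectivity needed is chemoselective hydroboration, secured by the bulk of 9-BBN, which reacts with the terminal vinyl group far faster than with the electron-poor 1,1-disubstituted enol triflate or the aromatic silylfuran. β-Hydride elimination is held back by the wide bite angle of dppf, which speeds up reductive elimination, and intermolecular coupling by dilution.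

**Step 16**
Reactants: 26 (11R)-11-(triethylsilyloxy)-16-(trimethylsilyl)-15,16-epoxylabda-8(17),13(16),14-triene
Product: 27 (11R)-16-(trimethylsilyl)-15,16-epoxylabda-8(17),13(16),14-trien-11-ol
Conditions: HF·pyridine, pyridine, THF, 0 °C → rt
Reagents that add atoms: none
Why: Fluoride-mediated cleavage of the triethylsilyl ether; the O–Si bond should be cleaved much faster than the aryl C–Si bond of the 2-silylfuran, and the buffered medium does not isomerise the exocyclic alkene.

**Step 17**
Reactants: 27 (11R)-16-(trimethylsilyl)-15,16-epoxylabda-8(17),13(16),14-trien-11-ol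
Product: 28 (11R)-16-(trimethylsilyl)-15,16-epoxylabda-8(17),13(16),14-trien-11-yl acetate
Conditions: Ac2O, DMAP, Et3N, CH2Cl2, rt
Reagents that add atoms: acetic anhydride, CC(=O)OC(C)=O
Why: DMAP-catalysed acetylation of the hindered secondary alcohol with retention at C11.

**Step 18**
Reactants: 28 (11R)-16-(trimethylsilyl)-15,16-epoxylabda-8(17),13(16),14-trien-11-yl acetate
Product: 30 (11R)-11-acetoxylabda-8(17),13-dien-16,15-olide, via hydroxybutenolide 29 (not isolated)
Conditions: O2, hν (visible), 5,10,15,20-tetraphenylporphyrin (cat.), CH2Cl2, −78 °C; then MeOH, NaBH4, −78 → 0 °C; 1 M HCl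
Reagents that add atoms: dioxygen, O=O
Why: Singlet-oxygen oxidation of a 2-silylfuran: [4+2] addition across C16/C15 and migration of silicon from C16 to oxygen make C16 the lactone carbonyl of 29, so the α-substituted regioisomer is the only one formed. NaBH4 then reduces the masked aldehyde C15 and the hydroxy acid closes to the butenolide on acidification. The furan reacts with singlet oxygen far faster than the 1,1-disubstituted alkene does in an ene reaction, and the acetate survives brief borohydride treatment at 0 °C.

## Compound list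

1 | 2,4,4-trimethylcyclohex-2-en-1-one | CC1=CC(C)(C)CCC1=O | starting material
2 | vinylmagnesium bromide | C=C[Mg]Br | starting material
3 | tert-butyl bromoacetate | CC(C)(C)OC(=O)CBr | starting material
4 | bromomagnesium (3S)-3-ethenyl-2,4,4-trimethylcyclohex-1-en-1-olate | C=C[C@H]1C(C)(C)CCC(O[Mg]Br)=C1C | intermediate
5 | tert-butyl 2-[(1R,2S)-2-ethenyl-1,3,3-trimethyl-6-oxocyclohexyl]acetate | C=C[C@H]1C(C)(C)CCC(=O)[C@]1(C)CC(=O)OC(C)(C)C | intermediate
6 | tert-butyl 2-[(1R,2S)-2-ethenyl-1,3,3-trimethyl-6-{2-[(4-methylphenyl)sulfonyl]hydrazinylidene}cyclohexyl]acetate (C=N geometry not defined) | C=C[C@H]1C(C)(C)CCC(=NNS(=O)(=O)c2ccc(C)cc2)[C@]1(C)CC(=O)OC(C)(C)C | intermediate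
7 | tert-butyl 2-[(1R,2S)-6-{1-(1,3,2-benzodioxaborol-2-yl)-2-[(4-methylphenyl)sulfonyl]hydrazinyl}-2-ethenyl-1,3,3-trimethylcyclohexyl]acetate (either configuration at the nitrogen-bearing ring carbon) | C=C[C@H]1C(C)(C)CCC(N(NS(=O)(=O)c2ccc(C)cc2)B2Oc3ccccc3O2)[C@]1(C)CC(=O)OC(C)(C)C | intermediate
8 | tert-butyl 2-[(1R,2S)-2-ethenyl-1,3,3-trimethylcyclohexyl]acetate | C=C[C@H]1C(C)(C)CCC[C@]1(C)CC(=O)OC(C)(C)C | intermediate
9 | 2-[(1R,2S)-2-ethenyl-1,3,3-trimethylcyclohexyl]acetic acid | C=C[C@H]1C(C)(C)CCC[C@]1(C)CC(=O)O | intermediate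
10 | (4S)-4-benzyl-1,3-thiazolidine-2-thione | S=C1N[C@@H](Cc2ccccc2)CS1 | starting material
11 | (4S)-4-benzyl-3-{2-[(1R,2S)-2-ethenyl-1,3,3-trimethylcyclohexyl]acetyl}-1,3-thiazolidine-2-thione | C=C[C@H]1C(C)(C)CCC[C@]1(C)CC(=O)N1[C@@H](Cc2ccccc2)CSC1=S | intermediate
12 | 3-bromofuran | Brc1ccoc1 | starting material
13 | 3-bromo-2-(trimethylsilyl)furan | C[Si](C)(C)c1occc1Br | intermediate
14 | [2-(trimethylsilyl)furan-3-yl]lithium | [Li]c1ccoc1[Si](C)(C)C | intermediate
15 | 2-[2-(trimethylsilyl)furan-3-yl]ethan-1-ol | OCCc1ccoc1[Si](C)(C)C | intermediate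
16 | 2-[2-(trimethylsilyl)furan-3-yl]acetaldehyde | O=CCc1ccoc1[Si](C)(C)C | intermediate
17 | (4S)-4-benzyl-3-{(1Z)-2-[(1S,2S)-2-ethenyl-1,3,3-trimethylcyclohexyl]-1-[(trichlorotitanio)oxy]ethenyl}-1,3-thiazolidine-2-thione | C=C[C@H]1C(C)(C)CCC[C@]1(C)/C=C(\O[Ti](Cl)(Cl)Cl)N1[C@@H](Cc2ccccc2)CSC1=S | intermediate
18 | (4S)-4-benzyl-3-{(2S,3R)-2-[(1S,2S)-2-ethenyl-1,3,3-trimethylcyclohexyl]-3-hydroxy-4-[2-(trimethylsilyl)furan-3-yl]butanoyl}-1,3-thiazolidine-2-thione | C=C[C@H]1C(C)(C)CCC[C@]1(C)[C@H](C(=O)N1[C@@H](Cc2ccccc2)CSC1=S)[C@@H](Cc1ccoc1[Si](C)(C)C)O | intermediate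
19 | (4S)-4-benzyl-3-{(2S,3R)-2-[(1S,2S)-2-ethenyl-1,3,3-trimethylcyclohexyl]-3-[(triethylsilyl)oxy]-4-[2-(trimethylsilyl)furan-3-yl]butanoyl}-1,3-thiazolidine-2-thione | C=C[C@H]1C(C)(C)CCC[C@]1(C)[C@H](C(=O)N1[C@@H](Cc2ccccc2)CSC1=S)[C@@H](Cc1ccoc1[Si](C)(C)C)O[Si](CC)(CC)CC | intermediate
20 | (2S,3R)-2-[(1S,2S)-2-ethenyl-1,3,3-trimethylcyclohexyl]-3-[(triethylsilyl)oxy]-4-[2-(trimethylsilyl)furan-3-yl]butanal | C=C[C@H]1C(C)(C)CCC[C@]1(C)[C@H](C=O)[C@@H](Cc1ccoc1[Si](C)(C)C)O[Si](CC)(CC)CC | intermediate
21 | (3R,4R)-3-[(1S,2S)-2-ethenyl-1,3,3-trimethylcyclohexyl]-4-[(triethylsilyl)oxy]-5-[2-(trimethylsilyl)furan-3-yl]pentan-2-ol (both epimers at C2) | C=C[C@H]1C(C)(C)CCC[C@]1(C)[C@H](C(C)O)[C@@H](Cc1ccoc1[Si](C)(C)C)O[Si](CC)(CC)CC | intermediate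
22 | (3S,4R)-3-[(1S,2S)-2-ethenyl-1,3,3-trimethylcyclohexyl]-4-[(triethylsilyl)oxy]-5-[2-(trimethylsilyl)furan-3-yl]pentan-2-one | C=C[C@H]1C(C)(C)CCC[C@]1(C)[C@H](C(C)=O)[C@@H](Cc1ccoc1[Si](C)(C)C)O[Si](CC)(CC)CC | intermediate
23 | potassium (3S,4R)-3-[(1S,2S)-2-ethenyl-1,3,3-trimethylcyclohexyl]-4-[(triethylsilyl)oxy]-5-[2-(trimethylsilyl)furan-3-yl]pent-1-en-2-olate | C=C[C@H]1C(C)(C)CCC[C@]1(C)[C@H](C(=C)[O-])[C@@H](Cc1ccoc1[Si](C)(C)C)O[Si](CC)(CC)CC.[K+] | intermediate
24 | (3S,4R)-3-[(1S,2S)-2-ethenyl-1,3,3-trimethylcyclohexyl]-4-[(triethylsilyl)oxy]-5-[2-(trimethylsilyl)furan-3-yl]pent-1-en-2-yl trifluoromethanesulfonate | C=C[C@H]1C(C)(C)CCC[C@]1(C)[C@H](C(=C)OS(=O)(=O)C(F)(F)F)[C@@H](Cc1ccoc1[Si](C)(C)C)O[Si](CC)(CC)CC | intermediate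
25 | (3S,4R)-3-{(1S,2S)-2-[2-(9-borabicyclo[3.3.1]nonan-9-yl)ethyl]-1,3,3-trimethylcyclohexyl}-4-[(triethylsilyl)oxy]-5-[2-(trimethylsilyl)furan-3-yl]pent-1-en-2-yl trifluoromethanesulfonate | B1(C2CCCC1CCC2)CC[C@H]1C(C)(C)CCC[C@]1(C)[C@H](C(=C)OS(=O)(=O)C(F)(F)F)[C@@H](Cc1ccoc1[Si](C)(C)C)O[Si](CC)(CC)CC | intermediate
26 | (11R)-11-(triethylsilyloxy)-16-(trimethylsilyl)-15,16-epoxylabda-8(17),13(16),14-triene; triethyl({(1R)-1-[(1S,4aS,8aS)-5,5,8a-trimethyl-2-methylidenedecahydronaphthalen-1-yl]-2-[2-(trimethylsilyl)furan-3-yl]ethyl}oxy)silane | C=C1CC[C@H]2C(C)(C)CCC[C@]2(C)[C@H]1[C@@H](Cc1ccoc1[Si](C)(C)C)O[Si](CC)(CC)CC | intermediate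
27 | (1R)-1-[(1S,4aS,8aS)-5,5,8a-trimethyl-2-methylidenedecahydronaphthalen-1-yl]-2-[2-(trimethylsilyl)furan-3-yl]ethan-1-ol | C=C1CC[C@H]2C(C)(C)CCC[C@]2(C)[C@H]1[C@@H](Cc1ccoc1[Si](C)(C)C)O | intermediate
28 | (1R)-1-[(1S,4aS,8aS)-5,5,8a-trimethyl-2-methylidenedecahydronaphthalen-1-yl]-2-[2-(trimethylsilyl)furan-3-yl]ethyl acetate | C=C1CC[C@H]2C(C)(C)CCC[C@]2(C)[C@H]1[C@@H](Cc1ccoc1[Si](C)(C)C)OC(C)=O | intermediate
29 | (1R)-2-(5-hydroxy-2-oxo-2,5-dihydrofuran-3-yl)-1-[(1S,4aS,8aS)-5,5,8a-trimethyl-2-methylidenedecahydronaphthalen-1-yl]ethyl acetate (both epimers at the lactol carbon) | C=C1CC[C@H]2C(C)(C)CCC[C@]2(C)[C@H]1[C@@H](CC1=CC(O)OC1=O)OC(C)=O | intermediate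
30 | (11R)-11-acetoxylabda-8(17),13-dien-16,15-olide; (1R)-2-(2-oxo-2,5-dihydrofuran-3-yl)-1-[(1S,4aS,8aS)-5,5,8a-trimethyl-2-methylidenedecahydronaphthalen-1-yl]ethyl acetate | C=C1CC[C@H]2C(C)(C)CCC[C@]2(C)[C@H]1[C@@H](CC1=CCOC1=O)OC(C)=O | target

## Step count and least certain steps

Total: 18 steps. Longest linear sequence: 15 steps (steps 1–5 and 9–18); the aldehyde 16 is made in 3 steps (steps 6–8) and joins at step 9.

**Step 15 (key step).** The likely failures are hydrolysis of the enol triflate under aqueous carbonate, protodeboronation, or β-hydride elimination from the alkylpalladium species before ring closure; hydroboration of the vinyl group between two quaternary carbons may also be slow. The fallback keeps the C7–C8 bond but forms it by carbonyl addition. It sets out from 24 and returns at 26. The borane 25 is made as before and oxidised with NaBO3·4H2O to the primary alcohol (3S,4R)-3-[(1S,2S)-2-(2-hydroxyethyl)-1,3,3-trimethylcyclohexyl]-4-[(triethylsilyl)oxy]-5-[2-(trimethylsilyl)furan-3-yl]pent-1-en-2-yl trifluoromethanesulfonate F1. Dess–Martin oxidation gives the corresponding 2-oxoethyl aldehyde F2. An intramolecular Nozaki–Hiyama–Kishi reaction (CrCl2, NiCl2 cat., DMF) adds the alkenylchromium at C8 to the C7 aldehyde and closes ring B as (11R)-11-(triethylsilyloxy)-16-(trimethylsilyl)-15,16-epoxylabda-8(17),13(16),14-trien-7-ol F3 (both C7 epimers). Formylation gives the allylic formate F4. Palladium-catalysed formate hydrogenolysis (Pd(OAc)2, PBu3, THF, reflux; Tsuji-type) delivers hydride to the more substituted allyl terminus C7, keeps the C8(17) methylene and gives 26.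

**Step 1.** Vinyl transfer may proceed with poor facial selectivity, because alkenyl Grignard reagents react partly through ligand-free copper species; addition at the β-carbon next to C4 may be slow; and C-alkylation of the magnesium enolate may be incomplete. The fallback separates the three tasks and replaces asymmetric catalysis by resolution. It sets out from 1 and returns at 5.
- 2 with CuBr·SMe2 (cat.) and Me3SiCl in THF gives racemic [(3-ethenyl-2,4,4-trimethylcyclohex-1-en-1-yl)oxy]trimethylsilane F5.
- MeLi releases the racemic lithium enolate F6, which is alkylated with 3 to the racemic trans keto ester F7.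
- CF3CO2H gives the racemic keto acid F8.
- Crystallisation with 1-phenylethylamine (the antipode that furnishes the less soluble salt with the wanted acid) gives the salt F9 of the (1R,2S) acid, and acidification gives 2-[(1R,2S)-2-ethenyl-1,3,3-trimethyl-6-oxocyclohexyl]acetic acid F10.
- tert-Butyl 2,2,2-trichloroacetimidate with BF3·OEt2 (cat.) re-forms 5.

**Step 3 (with step 2).** Hydrazone formation at the hindered carbonyl may be incomplete, or after hydride addition the hydrazine nitrogen may cyclise onto the ester. The fallback is a radical deoxygenation; it sets out from 5 and returns at 8. NaBH4 in MeOH gives tert-butyl 2-[(1R,2S)-2-ethenyl-6-hydroxy-1,3,3-trimethylcyclohexyl]acetate F11 (either carbinol epimer). 1,1'-Thiocarbonyldiimidazole gives the O-alkyl imidazole-1-carbothioate F12. Bu3SnH with AIBN in toluene at 110 °C (Barton–McCombie) gives 8; the C1 radical has no favourable cyclisation onto the vinyl group.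

**Step 9.** Carbon–carbon bond formation at the neopentyl-type enolate carbon may be slow, so that proton transfer to the enolisable aldehyde and its self-condensation compete, or the resident C10 centre may oppose the auxiliary. The fallback changes the stereocontrol element to the chelated transition state, which uses one equivalent of base and no free amine. It sets out from 9 and returns at 20. Acid 9 is coupled with (4R)-4-benzyl-1,3-thiazolidine-2-thione to the imide F13. TiCl4 (1.05 equiv) and i-Pr2NEt (1.0 equiv) without the pyrrolidinone, then 16, give through the thiocarbonyl-chelated transition state the syn adduct F14 with the same (2S,3R) chain. Et3SiOTf gives the silyl ether F15, and i-Bu2AlH gives 20.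

**Step 16.** The trimethylsilyl group may be lost from the furan together with the triethylsilyl ether, or cleavage at the hindered C11 may be slow. The fallback consumes the furyl silane first; it sets out from 26 and returns at 30. Singlet-oxygen oxidation of 26 under the conditions of step 18 gives the silyl-protected hydroxybutenolide F16 (not isolated), and NaBH4 gives (11R)-11-(triethylsilyloxy)labda-8(17),13-dien-16,15-olide F17. Aqueous HF in MeCN gives the 11-hydroxy butenolide F18, which is acetylated at once (Ac2O, DMAP) to 30.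

## Further compounds

F1 | step 15 | (3S,4R)-3-[(1S,2S)-2-(2-hydroxyethyl)-1,3,3-trimethylcyclohexyl]-4-[(triethylsilyl)oxy]-5-[2-(trimethylsilyl)furan-3-yl]pent-1-en-2-yl trifluoromethanesulfonate | OCC[C@H]1C(C)(C)CCC[C@]1(C)[C@H](C(=C)OS(=O)(=O)C(F)(F)F)[C@@H](Cc1ccoc1[Si](C)(C)C)O[Si](CC)(CC)CC
F2 | step 15 | (3S,4R)-3-[(1S,2S)-1,3,3-trimethyl-2-(2-oxoethyl)cyclohexyl]-4-[(triethylsilyl)oxy]-5-[2-(trimethylsilyl)furan-3-yl]pent-1-en-2-yl trifluoromethanesulfonate | O=CC[C@H]1C(C)(C)CCC[C@]1(C)[C@H](C(=C)OS(=O)(=O)C(F)(F)F)[C@@H](Cc1ccoc1[Si](C)(C)C)O[Si](CC)(CC)CC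
F3 | step 15 | (11R)-11-(triethylsilyloxy)-16-(trimethylsilyl)-15,16-epoxylabda-8(17),13(16),14-trien-7-ol (both C7 epimers) | C=C1C(O)C[C@H]2C(C)(C)CCC[C@]2(C)[C@H]1[C@@H](Cc1ccoc1[Si](C)(C)C)O[Si](CC)(CC)CC
F4 | step 15 | (11R)-11-(triethylsilyloxy)-16-(trimethylsilyl)-15,16-epoxylabda-8(17),13(16),14-trien-7-yl formate (both C7 epimers) | C=C1C(OC=O)C[C@H]2C(C)(C)CCC[C@]2(C)[C@H]1[C@@H](Cc1ccoc1[Si](C)(C)C)O[Si](CC)(CC)CC
F5 | step 1 | rac-[(3-ethenyl-2,4,4-trimethylcyclohex-1-en-1-yl)oxy]trimethylsilane | C=C[C@H]1C(C)(C)CCC(O[Si](C)(C)C)=C1C.C=C[C@@H]1C(C)(C)CCC(O[Si](C)(C)C)=C1C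
F6 | step 1 | rac-lithium 3-ethenyl-2,4,4-trimethylcyclohex-1-en-1-olate | C=C[C@H]1C(C)(C)CCC(O[Li])=C1C.C=C[C@@H]1C(C)(C)CCC(O[Li])=C1C
F7 | step 1 | rac-tert-butyl 2-[(1R*,2S*)-2-ethenyl-1,3,3-trimethyl-6-oxocyclohexyl]acetate | C=C[C@H]1C(C)(C)CCC(=O)[C@]1(C)CC(=O)OC(C)(C)C.C=C[C@@H]1C(C)(C)CCC(=O)[C@@]1(C)CC(=O)OC(C)(C)C
F8 | step 1 | rac-2-[(1R*,2S*)-2-ethenyl-1,3,3-trimethyl-6-oxocyclohexyl]acetic acid | C=C[C@H]1C(C)(C)CCC(=O)[C@]1(C)CC(=O)O.C=C[C@@H]1C(C)(C)CCC(=O)[C@@]1(C)CC(=O)O
F9 | step 1 | 1-phenylethan-1-aminium 2-[(1R,2S)-2-ethenyl-1,3,3-trimethyl-6-oxocyclohexyl]acetate (the amine, a single enantiomer, is written and drawn without its configuration) | C=C[C@H]1C(C)(C)CCC(=O)[C@]1(C)CC(=O)[O-].CC([NH3+])c1ccccc1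
F10 | step 1 | 2-[(1R,2S)-2-ethenyl-1,3,3-trimethyl-6-oxocyclohexyl]acetic acid | C=C[C@H]1C(C)(C)CCC(=O)[C@]1(C)CC(=O)O
F11 | step 3 | tert-butyl 2-[(1R,2S)-2-ethenyl-6-hydroxy-1,3,3-trimethylcyclohexyl]acetate (either carbinol epimer) | C=C[C@H]1C(C)(C)CCC(O)[C@]1(C)CC(=O)OC(C)(C)C
F12 | step 3 | tert-butyl 2-[(1R,2S)-2-ethenyl-6-[(1H-imidazol-1-ylcarbonothioyl)oxy]-1,3,3-trimethylcyclohexyl]acetate | C=C[C@H]1C(C)(C)CCC(OC(=S)n2ccnc2)[C@]1(C)CC(=O)OC(C)(C)C
F13 | step 9 | (4R)-4-benzyl-3-{2-[(1R,2S)-2-ethenyl-1,3,3-trimethylcyclohexyl]acetyl}-1,3-thiazolidine-2-thione | C=C[C@H]1C(C)(C)CCC[C@]1(C)CC(=O)N1[C@H](Cc2ccccc2)CSC1=S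
F14 | step 9 | (4R)-4-benzyl-3-{(2S,3R)-2-[(1S,2S)-2-ethenyl-1,3,3-trimethylcyclohexyl]-3-hydroxy-4-[2-(trimethylsilyl)furan-3-yl]butanoyl}-1,3-thiazolidine-2-thione | C=C[C@H]1C(C)(C)CCC[C@]1(C)[C@H](C(=O)N1[C@H](Cc2ccccc2)CSC1=S)[C@@H](Cc1ccoc1[Si](C)(C)C)O
F15 | step 9 | (4R)-4-benzyl-3-{(2S,3R)-2-[(1S,2S)-2-ethenyl-1,3,3-trimethylcyclohexyl]-3-[(triethylsilyl)oxy]-4-[2-(trimethylsilyl)furan-3-yl]butanoyl}-1,3-thiazolidine-2-thione | C=C[C@H]1C(C)(C)CCC[C@]1(C)[C@H](C(=O)N1[C@H](Cc2ccccc2)CSC1=S)[C@@H](Cc1ccoc1[Si](C)(C)C)O[Si](CC)(CC)CC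
F16 | step 16 | (11R)-15-hydroxy-11-(triethylsilyloxy)labda-8(17),13-dien-16,15-olide (both C15 epimers) | C=C1CC[C@H]2C(C)(C)CCC[C@]2(C)[C@H]1[C@@H](CC1=CC(O)OC1=O)O[Si](CC)(CC)CC
F17 | step 16 | (11R)-11-(triethylsilyloxy)labda-8(17),13-dien-16,15-olide | C=C1CC[C@H]2C(C)(C)CCC[C@]2(C)[C@H]1[C@@H](CC1=CCOC1=O)O[Si](CC)(CC)CC
F18 | step 16 | (11R)-11-hydroxylabda-8(17),13-dien-16,15-olide | C=C1CC[C@H]2C(C)(C)CCC[C@]2(C)[C@H]1[C@@H](CC1=CCOC1=O)O
A1 | alternative 1 | [4-(trimethylsilyl)but-3-yn-1-yl]magnesium bromide | C[Si](C)(C)C#CCC[Mg]Br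
A2 | alternative 1 | tert-butyl 2-{(1R,2S)-1,3,3-trimethyl-6-oxo-2-[4-(trimethylsilyl)but-3-yn-1-yl]cyclohexyl}acetate | C[Si](C)(C)C#CCC[C@H]1C(C)(C)CCC(=O)[C@]1(C)CC(=O)OC(C)(C)C
A3 | alternative 2 | (2E,6E)-farnesyl diphosphate | CC(C)=CCC/C(C)=C/CC/C(C)=C/COP(=O)(O)OP(=O)(O)O
A4 | alternative 2 | (5S,9S,10S)-albicanol; [(1S,4aS,8aS)-5,5,8a-trimethyl-2-methylidenedecahydronaphthalen-1-yl]methanol | C=C1CC[C@H]2C(C)(C)CCC[C@]2(C)[C@H]1CO
A5 | alternative 2 | albicanal; (1S,4aS,8aS)-5,5,8a-trimethyl-2-methylidenedecahydronaphthalene-1-carbaldehyde | C=C1CC[C@H]2C(C)(C)CCC[C@]2(C)[C@H]1C=O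
A6 | alternative 3 | (2Z,5R)-5-[(tert-butyldimethylsilyl)oxy]-3-iodo-5-[(1S,4aS,8aS)-5,5,8a-trimethyl-2-methylidenedecahydronaphthalen-1-yl]pent-2-en-1-ol | C=C1CC[C@H]2C(C)(C)CCC[C@]2(C)[C@H]1[C@@H](C/C(I)=C/CO)O[Si](C)(C)C(C)(C)C
A7 | alternative 3 | (11R)-11-(tert-butyldimethylsilyloxy)labda-8(17),13-dien-16,15-olide | C=C1CC[C@H]2C(C)(C)CCC[C@]2(C)[C@H]1[C@@H](CC1=CCOC1=O)O[Si](C)(C)C(C)(C)C
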